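- Reckon J in mM, not in percent. From the dusk run, take the late rate v, the J gained per hour between its readings at 20.0 min and 40.0 min: 22.5 mM h⁻¹, a reading that carries the scatter.

- dusk: Z 0.15 M; G 10 µM; run made earlier
- flask: Z 0.10 M; G 10 µM; time 2.0 h

dusk run (percent of the Z charged)

| time / min | J / % | Q / % | Z / % |
|---|---|---|---|
| 2.50 | 0.1 | 1.4 | 98.4 |
| 8.00 | 0.9 | 3.6 | 95.2 |
| 12.0 | 1.3 | 5.2 | 94.1 |
| 20.0 | 3.6 | 6.5 | 90.1 |
| 30.0 | 5.3 | 9.1 | 86.2 |
| 40.0 | 8.6 | 9.7 | 82.2 |

(each reading ± 0.3 percentage points)

1. J at 2.0 h, in percent of the Z charged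
2. concentration of Q in solution at 2.0 h, in percent of saturation

- solid, in amounts per volume of the solution: Z
- at the start none of Z is in solution
- Q is what Z becomes in solution
- Q means what is dissolved; the solid is not counted in it

- Carry v to the flask, which holds the same 10 µM of G. The dusk run lost Z at 40.0 mM h⁻¹, so at that pace the flask's 0.10 M of Z lasts 2.50 h, longer than the 2.0 h asked.
- Set the upper extreme: let the flask make J at v from the start, which gives 45.0%.
- Set the lower extreme: hold the dusk run's mean rate over its first 40.0 min, 19.3 mM h⁻¹, which is slower than v and gives 38.6%. I expect the flask between the two, if its rate climbs from that mean towards v.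
- Compute only the correction: the line through those two dusk readings meets zero J at the hold-up τ (an induction period), 5.60 min, also a reading with its scatter, and short against 2.0 h. My estimate for the flask at the asked time t is v(t − τ), or 42.9%.
- Note the forecast: with its view that “J formation rises less than proportionally with Q”, it gives 38%, lower than my estimate, and 18% of saturation.
- Read the flask: it gives 39.7% of J, 3.2 percentage points under my estimate, with Q at 62.3% of saturation.

    Q + G ⇌ E (K = 95.0 M⁻¹, k = 8.20 × 10⁵ M⁻¹ h⁻¹)
    E ⇌ G + J (K = 0.0550 M, k = 6300 h⁻¹)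
    Z ⇌ Q, rate k3*(cs3 - [Q]) while solid is left; crystals form when [Q] > cs3 (solubility = 33.0 mM, k = 1.70 h⁻¹)

- Compare in mM: the dusk run at 2.0 h holds 26.5% of its charge, 39.7 mM, and the flask 39.7 mM. Between 1.00 h and 2.00 h the flask gains 20.2 mM h⁻¹, against v of 22.5 mM h⁻¹.
- Take the neighbour, the same flask read at 30 min: v and τ give 9.15%, and the computed result is 8.31%.

All runs were generated by integration for an exercise; the scatter is artificial.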